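## Structural features

The target is a pentamer of guaiacyl C6–C3 units in which ring A (4-hydroxy-3-methoxyphenyl) is the benzyl group on C8' of a tetrahydrofuran that also carries CH2OH on C8 and ring B on C7, with the (7R,8S,8'S) arrangement that places the aryl group trans to CH2OH and CH2OH cis to the benzyl group. Rings B, C and D are each the benzo ring of a trans-2-aryl-3-(hydroxymethyl)-7-methoxy-2,3-dihydrobenzofuran (units 1, 2 and 3, called the B, C and D units below), linked head to tail so that C2 of one unit is bonded to C5 of the next arene, and ring E (4-hydroxy-3-methoxyphenyl) ends the chain. Nine stereocentres stand in four groups of neighbours, C7/C8/C8' in the tetrahydrofuran and C2/C3 in each unit. The B and C units are (2S,3R) but the D unit is (2R,3S), so the chain is not a plain repeat. The fragile groups are four benzylic C–O bonds (C7–O and three C2–O), each para to an oxygen of its aryl group and therefore open to acid ionisation and hydrogenolysis, two free phenols that oxidise easily and can form quinone methides, and six hydroxyl groups in all. The real difficulty is to build three trans-dihydrobenzofurans one after another with absolute control and to tell the one carbon on ring B that becomes C7 apart from the three CH2OH carbons on C3 of the units. The key step uses the recurring pattern C3a–C3(one-carbon group)–C2(aryl)–O1, which is what a 2-arylchroman-4-one leaves when its fused arene carbon C4a moves from C4 to C3, so that C4 becomes the exocyclic carbon and the pyranone shrinks to the dihydrofuran.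

## Logic of the disconnections

**54 to 52.** 54 is 53 without its five silyl ethers, and 53 is opened at the O–C7 bond of the tetrahydrofuran to give 52. The cut is placed there because C7 is benzylic and para to the ring B oxygen, so the bond can be made by ionisation and both C7 epimers of 52 converge. One ring and one stereocentre are removed. The forward step must ionise only the C7 hydroxyl and stop before ring A or the other benzylic ethers react.

**52 to 49 and 38.** 52 comes from 51 by reduction, and 51 is cut at C7–C8 into 49 and 38. This separates the whole oligomeric part, 38, from 49, which already holds C8', C9 and C9'. The forward aldol must add anti to the C8' benzyl group; the C7 carbinol configuration need not be controlled because the ring closure erases it.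

**49 to 39, 42 and 45.** 49 comes from 47 by way of 48, 47 is cut at C8–C8' into 44 and 45, 44 is cut at its N-acyl bond into 41 and 42, and 41 is 39 with its phenol silylated. 39, 42 and 45 are commercial, so the side branch is short. The demand is high facial selectivity in the alkylation with the enantiomer of the auxiliary that gives (S).

**38 to 35.** No skeletal bond is cut: 38 comes from 37 by silylation, 37 from 36 by oxidation of the one benzylic alcohol, and 36 from 35 by reduction of four esters and one pivalate. Keeping every one-carbon group as a methyl ester up to 35 gives a single global reduction and keeps an electron-withdrawing group next to each benzylic ether carbon through all acidic steps. The demand is that the oxidant picks the benzylic alcohol out of four primary alcohols and a phenol.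

**35 to 29 and 32.** 35 is cut at C3–C3a of the D unit, which redraws it as 33 (ring contraction in reverse), and 33 is cut at C2–aryl into 29 and 32; 32 comes from 30 by way of 31. Ring E must be electron-poor during the contraction, hence its pivalate. This addition needs the facial sense opposite to that of the first two.

**29 to 24.** The pyranone of 29 is cut at O1–C2 and C2–C3 (one carbon from 6) to give 27, and 27 goes back through 26 to 24 by restoring the pivalate and replacing acetyl by bromine (the two acetyl carbons come from 3). The bromine and pivalate on ring D of 24 are thus the masked chromone. The forward steps must free the phenol without opening the finished units.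

**24 to 16.** The same cuts are made one unit inward: 24 to 22 (C3–C3a of the C unit), 22 to 21 and 13 (C2–aryl), and 21 through 19 and 18 to 16. Growth runs from ring B outward on purpose: every flavanone that is contracted then carries an electron-poor, acyloxy-bearing 2-aryl group, whereas growth in the other direction would place an electron-rich dihydrobenzofuran at C2.

**16 to 14 (key) and 14 to 8 and 13.** 16 is cut at C3–C3a and redrawn as the six-membered ketone 14 with C4a on C4, and 14 is cut at C2–aryl into 8 and 13. One ring, one C–C bond and one stereocentre are traded for two flat, achiral partners. The forward step must make the fused ring migrate and not the 2-aryl group.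

**8 and 13 to 1, 3, 6, 9 and 11.** 8 goes back to 5 and 6, 5 to 2 and 3, and 2 to 1; 13 goes back through 12 to 10 and 11, and 10 to 9. Boron must enter at the C–H para to the ester oxygen so that the bromine survives for the next cycle.

## Other disconnections considered

Alternative 1: The cut runs through C7'–C8' and C8–C7 at the tetrahydrofuran end and leaves the oligomer untouched.
- Forward step: dithiane A2, lithiated with BuLi, would add to the (5S)-menthyloxybutenolide A3 trans to the acetal substituent, and the anionic adduct would be trapped in the same flask by aldehyde 38 to give A1 with the C7 carbinol as a mixture. No ring closes; reductive removal of the dithiane, reduction of the lactone and of the acetal carbon, and acid closure of O–C7 would follow.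
- In its favour: three components join in one flask; the acetal auxiliary fixes C8' and, through trans trapping, C8; A2 and A3 each need about two steps.
- Against it here: it addresses only the last three stereocentres and still needs 38, that is, the whole chosen sequence up to step 22. Reductive desulfurisation would have to be done on a molecule with three hydrogenolysable benzylic aryl ethers, and the dithiane anion is bulky next to the new C8 centre.
- Comparison: on structure both plans make C7–C8 by an aldol-type addition and differ only in how C8' is set. On mechanism both rely on anti addition to a β-substituted lactone enolate and on acid closure, so they are equals in stereocontrol. On step economy the alternative is the better in the side branch (about four steps for A2 and A3 against four for 49, but with no separate auxiliary removal) and the worse after the union, where desulfurisation is added. It complements the ring contraction and does not replace it.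

Alternative 2: The cut removes C2–C3 of the B and C units together and leaves two ArO–CH2–Ar ether links and two aryl diazoacetate groups in the open precursor A5, whose ring D end is a D unit block derived from A6.
- Forward step: with Rh2(R-PTTL)4 or its mirror image each diazo group of A5 would be decomposed, and the carbene carbon would insert into the neighbouring benzylic C–H bond through a five-membered transition state, closing both oxygen rings. DBU would then equilibrate C3 to give the trans,trans triester A4.
- In its favour: two rings and four stereocentres arise in one neutral, non-oxidising step, so no finished benzylic ether meets mineral acid; on this point the alternative is the better plan. The ether links come from simple benzylations, which makes the assembly convergent.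
- Against it here: such insertions tend to give the cis product first, so C2 rests on the catalyst and C3 must be corrected afterwards. Two carbenes must react with the same sense at crowded, doubly ortho-substituted sites, with carbene dimerisation and attack on the neighbouring methoxy group as competitors. Each diazo ester needs an arylacetic ester ortho to the ether oxygen, and the D unit, of opposite sense, must come from another reaction.
- Comparison: on structure A4 matches 24 and 35 in oxidation level, and both plans share the trans equilibration at C3. On mechanism the chosen plan sets C2 first and relays it to C3 by substrate control, which is a surer relay than catalyst control at two sites at once, while the alternative is gentler to the finished units. On step economy the alternative is the better if the double insertion is selective and the equal if the two insertions must be run in turn.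

Alternative 3: The cut removes C2–C3 and O1–C2 of the D unit, so that C2 with ring E enters as a one-carbon partner.
- Forward step: Cs2CO3 would eliminate the sulfonyl group of A7 to give the ortho-quinone methide A9 and deprotonate the chiral benzylsulfonium salt A8 to the ylide A10. Addition of the ylide carbon to the methide carbon forms C2–C3, and the phenoxide then closes O–C2 by 5-exo-tet displacement of the sulfonium leaving group to give A6.
- In its favour: the trans outcome follows from the anti betaine; C3 arrives at the alcohol oxidation level, which spares a later reduction (the better on this point); the conditions are mildly basic, with no oxidant and no transition metal.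
- Against it here: it builds only one unit of three, and the one that is least demanding in the chosen plan. Absolute control rests on a stoichiometric chiral sulfonium group acting in a two-stage, partly reversible addition (the enantiomer drawn for A8 is illustrative). A9 carries a CH2OSi group on the methide carbon and could tautomerise before it is trapped. The ring D ester of A6 is a handle for the ether-linked A5, not for the chromone chemistry of the chosen plan.
- Comparison: on structure A6 equals the D unit part of 38, and the two plans are equals in trans selectivity. On mechanism the alternative forms both ring bonds in one event where the chosen plan needs addition and contraction, but it sets C2 and C3 in one reagent-controlled step of uncertain sense. On step economy it is the better for the D unit alone (about three steps against five per cycle) and the worse for the whole target, because it does not iterate.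

Key step: step 7

Remarks on the chemistry (assumptions):
- Shorthand in names: "B–C triester" is the B unit bonded through its C2 to C5 of the C unit, with CO2Me on C5 of ring B and on C3 of both units; "B–C–D" adds the D unit in the same way; ArX is the aryl group of 38 (38 without its CHO group).
- The facial sense of the palladium-catalysed addition is assigned by analogy with β-substituted cyclic enones: (R)-t-BuPyOX for a (2S)-flavanone and (S)-t-BuPyOX for a (2R)-flavanone. If the sense is the reverse, the two ligands change places and nothing else changes.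
- Boron is placed para to the pivalate by C–H borylation, because a halide-based borylation of 10 would consume the bromine needed for the next cycle and put boron ortho to oxygen.
- The free boronic acids, not their pinacol esters, are used in the additions.
- The D unit is (2R,3S) while the B and C units are (2S,3R), so the third addition uses the mirror-image ligand.
- The ring B acetyl group is introduced by bromination and Stille coupling, not by a Fries shift on a deactivated guaiacyl ester, where Lewis acid would threaten the methyl ether.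

Step 1
Reactants: 1 methyl vanillate (methyl 4-hydroxy-3-methoxybenzoate)
Product: 2 methyl 3-bromo-4-hydroxy-5-methoxybenzoate
Conditions: Br2 (1.05 equiv), AcOH, rt
Reagents that add atoms: bromine, BrBr
Why: Electrophilic aromatic bromination; the free hydroxyl directs to its only open ortho position, which is also meta to the ester.

Step 2
Reactants: 2 methyl 3-bromo-4-hydroxy-5-methoxybenzoate; 3 tributyl(1-ethoxyvinyl)stannane
Product: 5 methyl 3-acetyl-4-hydroxy-5-methoxybenzoate, via enol ether 4 (not isolated)
Conditions: PdCl2(PPh3)2 (5 mol %), toluene, 100 °C; then 1 M HCl, THF, rt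
Reagents that add atoms: water, O
Why: Stille coupling (zerovalent palladium cycle) of the aryl bromide with an acetyl-anion equivalent, then hydrolysis of the enol ether; the neutral coupling tolerates the free phenol and the ester.

Step 3
Reactants: 5 methyl 3-acetyl-4-hydroxy-5-methoxybenzoate; 6 N,N-dimethylformamide dimethyl acetal
Product: 8 methyl 8-methoxy-4-oxo-4H-chromene-6-carboxylate (ring B chromone), via enaminone 7 (not isolated)
Conditions: 6 (2 equiv), toluene, 95 °C; then TsOH·H2O, CH2Cl2, 40 °C
Reagents that add atoms: none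
Why: Standard chromone synthesis: condensation of the ortho-hydroxyacetophenone to the enaminone, then acid-promoted 6-endo addition of the phenol and loss of dimethylamine; the acetal carbon becomes C2.

Step 4
Reactants: 9 2-bromo-6-methoxyphenol
Product: 10 2-bromo-6-methoxyphenyl pivalate
Conditions: pivaloyl chloride, Et3N, DMAP (cat.), CH2Cl2, 0 °C to rt
Reagents that add atoms: pivaloyl chloride, CC(C)(C)C(Cl)=O
Why: O-Acylation of a phenol; the pivalate is chosen because it resists acidic orthoformate and makes the future 2-aryl group electron-poor.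

Step 5
Reactants: 10 2-bromo-6-methoxyphenyl pivalate; 11 bis(pinacolato)diboron
Product: 13 [3-bromo-5-methoxy-4-(pivaloyloxy)phenyl]boronic acid, via pinacol boronate 12 (not isolated)
Conditions: [Ir(OMe)(cod)]2 (1.5 mol %), 4,4'-di-tert-butyl-2,2'-bipyridine (3 mol %), THF, 80 °C; then NaIO4, THF–H2O, 1 M HCl, rt
Reagents that add atoms: water, O
Why: Iridium-catalysed aromatic C–H borylation under steric control: in this 1,2,3-trisubstituted arene only the C–H para to the ester oxygen has no ortho neighbour, and the C–Br bond is left alone. Oxidative cleavage of the pinacol ester then frees the boronic acid.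

Step 6
Reactants: 8 methyl 8-methoxy-4-oxo-4H-chromene-6-carboxylate; 13 [3-bromo-5-methoxy-4-(pivaloyloxy)phenyl]boronic acid
Product: 14 methyl (2S)-2-[3-bromo-5-methoxy-4-(pivaloyloxy)phenyl]-8-methoxy-4-oxochroman-6-carboxylate (ring B flavanone)
Conditions: Pd(OCOCF3)2 (5 mol %), (R)-t-BuPyOX [(R)-4-tert-butyl-2-(pyridin-2-yl)-4,5-dihydrooxazole] (6 mol %), NH4PF6 (30 mol %), H2O (5 equiv), ClCH2CH2Cl, 60 °C
Reagents that add atoms: none
Why: Asymmetric conjugate addition of an arylboronic acid to a chromone under divalent palladium catalysis (transmetalation, enantio-determining insertion of C2=C3 into the aryl–palladium bond, protonolysis of the palladium enolate). The ligand sets C2 as S, and the aryl bromide survives because no zerovalent palladium is formed.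

Step 7
Reactants: 14 methyl (2S)-2-[3-bromo-5-methoxy-4-(pivaloyloxy)phenyl]-8-methoxy-4-oxochroman-6-carboxylate
Product: 16 dimethyl (2S,3S)-2-[3-bromo-5-methoxy-4-(pivaloyloxy)phenyl]-7-methoxy-2,3-dihydrobenzofuran-3,5-dicarboxylate (trans diester of the B unit), via methyl enol ether 15 (not isolated)
Conditions: PhI(OAc)2 (1.2 equiv), H2SO4 (1.5 equiv), HC(OMe)3, 0 °C to rt
Reagents that add atoms: trimethyl orthoformate, COC(OC)OC
Why: Acid and orthoformate convert the C4 ketone into methyl enol ether 15, whose C3 attacks the trivalent iodine of PhI(OAc)2 on the face away from the C2 aryl group; capture by methanol gives a C3 iodane ketal with iodine equatorial and trans to that aryl group. The fused-ring carbon C4a, antiperiplanar to the C3–I bond, then moves from C4 to C3 as iodobenzene leaves (iodine becomes monovalent), and the dimethoxycarbenium ion left at C4 loses a methyl group to give the ester. The closest known reaction type is the oxidative ring contraction of flavanones to methyl trans-2-aryl-2,3-dihydrobenzofuran-3-carboxylates by trivalent iodine in orthoformate, a cyclic case of the 1,2-aryl shift that turns aryl ketones into arylacetic esters. The dihydrofuran ring is therefore closed by contraction of the pyranone through a 1,2-aryl shift (new bond C3–C3a), not by a ring-closing attack of oxygen or carbon. The one new stereocentre, C3, is controlled by C2: anti iodination followed by migration with inversion puts the ester trans to the aryl group, and because C3 stays epimerisable next to the ester, the more stable trans isomer is also the thermodynamic one. C2, set in step 6, takes no part. The step needs the fused ring to migrate faster than the C2 aryl group (which would lead to an isoflavone), faster than elimination to the flavone and faster than plain C3 methoxylation; the ring oxygen ortho to C4a makes the fused ring the better migrating group, while pivalate and bromine make the C2 aryl group electron-poor. The pivalate, both methyl esters and the aryl bromide are inert to the acidic, mildly oxidising medium.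

Step 8
Reactants: 16 dimethyl (2S,3S)-2-[3-bromo-5-methoxy-4-(pivaloyloxy)phenyl]-7-methoxy-2,3-dihydrobenzofuran-3,5-dicarboxylate; 3 tributyl(1-ethoxyvinyl)stannane
Product: 18 dimethyl (2S,3S)-2-[3-acetyl-5-methoxy-4-(pivaloyloxy)phenyl]-7-methoxy-2,3-dihydrobenzofuran-3,5-dicarboxylate, via enol ether 17 (not isolated)
Conditions: PdCl2(PPh3)2 (5 mol %), toluene, 100 °C; then 1 M HCl, THF, 0 °C to rt
Reagents that add atoms: water, O
Why: Stille coupling at the aryl bromide ortho to the pivalate, then mild hydrolysis of the enol ether; the neutral conditions leave the C3 ester and the pivalate alone.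

Step 9
Reactants: 18 dimethyl (2S,3S)-2-[3-acetyl-5-methoxy-4-(pivaloyloxy)phenyl]-7-methoxy-2,3-dihydrobenzofuran-3,5-dicarboxylate
Product: 19 dimethyl (2S,3S)-2-(3-acetyl-4-hydroxy-5-methoxyphenyl)-7-methoxy-2,3-dihydrobenzofuran-3,5-dicarboxylate
Conditions: K2CO3 (1.5 equiv), MeOH–THF, 0 °C to rt; aq. NH4Cl
Reagents that add atoms: none
Why: Base-mediated methanolysis (transesterification) of a phenyl ester activated by the ortho acetyl group; methyl esters are unchanged in methanol, and C3 can only equilibrate to the trans configuration it already has.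

Step 10
Reactants: 19 dimethyl (2S,3S)-2-(3-acetyl-4-hydroxy-5-methoxyphenyl)-7-methoxy-2,3-dihydrobenzofuran-3,5-dicarboxylate; 6 N,N-dimethylformamide dimethyl acetal
Product: 21 dimethyl (2S,3S)-7-methoxy-2-(8-methoxy-4-oxo-4H-chromen-6-yl)-2,3-dihydrobenzofuran-3,5-dicarboxylate (ring C chromone), via enaminone 20 (not isolated)
Conditions: 6 (2 equiv), toluene, 90 °C; then TsOH·H2O, CH2Cl2, rt
Reagents that add atoms: none
Why: Enaminone formation and acid-promoted closure as in step 3; once the phenol oxygen is part of the chromone it is a poor donor, which steadies the benzylic ether of the B unit.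

Step 11
Reactants: 21 dimethyl (2S,3S)-7-methoxy-2-(8-methoxy-4-oxo-4H-chromen-6-yl)-2,3-dihydrobenzofuran-3,5-dicarboxylate; 13 [3-bromo-5-methoxy-4-(pivaloyloxy)phenyl]boronic acid
Product: 22 dimethyl (2S,3S)-2-{(2S)-2-[3-bromo-5-methoxy-4-(pivaloyloxy)phenyl]-8-methoxy-4-oxochroman-6-yl}-7-methoxy-2,3-dihydrobenzofuran-3,5-dicarboxylate (ring C flavanone)
Conditions: Pd(OCOCF3)2 (5 mol %), (R)-t-BuPyOX (6 mol %), NH4PF6 (30 mol %), H2O (5 equiv), ClCH2CH2Cl, 60 °C
Reagents that add atoms: none
Why: The same palladium-catalysed asymmetric conjugate addition as in step 6; the new C2 is set as S by the ligand, since the existing stereocentres are remote from the reacting double bond.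

Step 12
Reactants: 22 dimethyl (2S,3S)-2-{(2S)-2-[3-bromo-5-methoxy-4-(pivaloyloxy)phenyl]-8-methoxy-4-oxochroman-6-yl}-7-methoxy-2,3-dihydrobenzofuran-3,5-dicarboxylate
Product: 24 B–C triester bearing ring D as 3-bromo-5-methoxy-4-(pivaloyloxy)phenyl (each unit 2S,3S-trans), via methyl enol ether 23 (not isolated)
Conditions: PhI(OAc)2 (1.2 equiv), H2SO4 (1.0 equiv), HC(OMe)3, 0 °C to rt
Reagents that add atoms: trimethyl orthoformate, COC(OC)OC
Why: The same oxidative 1,2-aryl shift with ring contraction as in step 7, now with ring C migrating; the new C3 is set trans to the new C2 by the same relay. The C3 ester of the B unit disfavours ionisation of its benzylic ether, and the acid charge is kept low.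

Step 13
Reactants: 24 B–C triester bearing ring D as 3-bromo-5-methoxy-4-(pivaloyloxy)phenyl; 3 tributyl(1-ethoxyvinyl)stannane
Product: 26 B–C triester bearing ring D as 3-acetyl-5-methoxy-4-(pivaloyloxy)phenyl (each unit 2S,3S-trans), via enol ether 25 (not isolated)
Conditions: PdCl2(PPh3)2 (5 mol %), toluene, 100 °C; then 1 M HCl, THF, 0 °C to rt
Reagents that add atoms: water, O
Why: Stille coupling and enol ether hydrolysis as in step 8.

Step 14
Reactants: 26 B–C triester bearing ring D as 3-acetyl-5-methoxy-4-(pivaloyloxy)phenyl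
Product: 27 B–C triester bearing ring D as 3-acetyl-4-hydroxy-5-methoxyphenyl (each unit 2S,3S-trans)
Conditions: K2CO3 (1.5 equiv), MeOH–THF, 0 °C to rt; aq. NH4Cl
Reagents that add atoms: none
Why: Methanolysis of the activated phenyl pivalate as in step 9.

Step 15
Reactants: 27 B–C triester bearing ring D as 3-acetyl-4-hydroxy-5-methoxyphenyl; 6 N,N-dimethylformamide dimethyl acetal
Product: 29 B–C triester bearing ring D as 8-methoxy-4-oxo-4H-chromen-6-yl (ring D chromone), via enaminone 28 (not isolated)
Conditions: 6 (2 equiv), toluene, 90 °C; then TsOH·H2O, CH2Cl2, rt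
Reagents that add atoms: none
Why: Enaminone formation and closure to the chromone as in steps 3 and 10.

Step 16
Reactants: 30 2-methoxy-4-(4,4,5,5-tetramethyl-1,3,2-dioxaborolan-2-yl)phenol
Product: 31 2-methoxy-4-(4,4,5,5-tetramethyl-1,3,2-dioxaborolan-2-yl)phenyl pivalate
Conditions: pivaloyl chloride, Et3N, DMAP (cat.), CH2Cl2, 0 °C to rt
Reagents that add atoms: pivaloyl chloride, CC(C)(C)C(Cl)=O
Why: O-Acylation of the phenol; the pivalate again makes the future 2-aryl group (ring E) a poor migrating group and protects the phenol from the oxidant.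

Step 17
Reactants: 31 2-methoxy-4-(4,4,5,5-tetramethyl-1,3,2-dioxaborolan-2-yl)phenyl pivalate
Product: 32 [3-methoxy-4-(pivaloyloxy)phenyl]boronic acid
Conditions: NaIO4, NH4OAc, acetone–H2O, rt
Reagents that add atoms: water, O
Why: Oxidative cleavage of the pinacol diol drives hydrolysis of the boronic ester to the free acid, the form that transmetalates readily in the aqueous palladium system.

Step 18
Reactants: 29 B–C triester bearing ring D as 8-methoxy-4-oxo-4H-chromen-6-yl; 32 [3-methoxy-4-(pivaloyloxy)phenyl]boronic acid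
Product: 33 B–C triester bearing ring D as (2R)-8-methoxy-2-[3-methoxy-4-(pivaloyloxy)phenyl]-4-oxochroman-6-yl (ring D flavanone)
Conditions: Pd(OCOCF3)2 (5 mol %), (S)-t-BuPyOX (6 mol %), NH4PF6 (30 mol %), H2O (5 equiv), ClCH2CH2Cl, 60 °C
Reagents that add atoms: none
Why: The same palladium-catalysed conjugate addition with the mirror-image ligand, so that the aryl group enters on the opposite face and C2 of the future D unit is R; catalyst control is expected to override the remote stereocentres.

Step 19
Reactants: 33 B–C triester bearing ring D as (2R)-8-methoxy-2-[3-methoxy-4-(pivaloyloxy)phenyl]-4-oxochroman-6-yl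
Product: 35 B–C–D tetraester bearing ring E as 3-methoxy-4-(pivaloyloxy)phenyl (B unit 2S,3S / C unit 2S,3S / D unit 2R,3R), via methyl enol ether 34 (not isolated)
Conditions: PhI(OAc)2 (1.2 equiv), H2SO4 (1.0 equiv), HC(OMe)3, 0 °C to rt
Reagents that add atoms: trimethyl orthoformate, COC(OC)OC
Why: Third oxidative 1,2-aryl shift with ring contraction (ring D migrates); C3 of the D unit follows its (R)-C2 to the trans ester. Ring E carries an acyloxy group and no free phenol, so it is neither oxidised nor prone to migrate.

Step 20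
Reactants: 35 B–C–D tetraester bearing ring E as 3-methoxy-4-(pivaloyloxy)phenyl
Product: 36 B–C–D tetrakis(hydroxymethyl) compound bearing ring E as 4-hydroxy-3-methoxyphenyl (B unit 2S,3R / C unit 2S,3R / D unit 2R,3S)
Conditions: LiAlH4 (6 equiv), THF, 0 °C; aq. potassium sodium tartrate (KNaC4H4O6)
Reagents that add atoms: none
Why: Hydride reduction of four methyl esters to primary alcohols, with reductive cleavage of the pivalate in the same flask; once C3 bears CH2OH it can no longer epimerise.

Step 21
Reactants: 36 B–C–D tetrakis(hydroxymethyl) compound bearing ring E as 4-hydroxy-3-methoxyphenyl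
Product: 37 B–C–D tris(hydroxymethyl) ring B carbaldehyde bearing ring E as 4-hydroxy-3-methoxyphenyl
Conditions: MnO2 (activated, excess), THF–CH2Cl2, rt
Reagents that add atoms: none
Why: Chemoselective oxidation: MnO2 takes the benzylic alcohol on ring B to the aldehyde and leaves the three non-benzylic primary alcohols alone; guaiacyl phenols of the vanillyl alcohol type tolerate this oxidant.

Step 22
Reactants: 37 B–C–D tris(hydroxymethyl) ring B carbaldehyde bearing ring E as 4-hydroxy-3-methoxyphenyl
Product: 38 B–C–D tris(tert-butyldimethylsilyloxymethyl) ring B carbaldehyde bearing ring E as 4-(tert-butyldimethylsilyloxy)-3-methoxyphenyl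
Conditions: t-BuMe2SiCl (6 equiv), imidazole, DMF, rt
Reagents that add atoms: tert-butyldimethylsilyl chloride, CC(C)(C)[Si](C)(C)Cl
Why: Silylation of the three primary alcohols and the phenol so that no acidic proton meets the enolate in step 27.

Step 23
Reactants: 39 3-(4-hydroxy-3-methoxyphenyl)propanoic acid
Product: 41 3-[4-(tert-butyldimethylsilyloxy)-3-methoxyphenyl]propanoic acid, via silyl ester 40 (not isolated)
Conditions: t-BuMe2SiCl (2.3 equiv), imidazole, DMF, rt; then AcOH–H2O–THF, rt
Reagents that add atoms: tert-butyldimethylsilyl chloride, CC(C)(C)[Si](C)(C)Cl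
Why: Silylation of phenol and acid followed by selective hydrolysis of the much more labile silyl ester under mild acid, which spares the aryl silyl ether.

Step 24
Reactants: 41 3-[4-(tert-butyldimethylsilyloxy)-3-methoxyphenyl]propanoic acid; 42 (R)-4-benzyloxazolidin-2-one
Product: 44 (R)-4-benzyl-3-{3-[4-(tert-butyldimethylsilyloxy)-3-methoxyphenyl]propanoyl}oxazolidin-2-one, via mixed anhydride 43 (not isolated)
Conditions: pivaloyl chloride, Et3N, THF, −20 °C; then 42, LiCl, rt
Reagents that add atoms: none
Why: N-Acylation of the oxazolidinone through the mixed pivalic anhydride, which is attacked at the less hindered carbonyl.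

Step 25
Reactants: 44 (R)-4-benzyl-3-{3-[4-(tert-butyldimethylsilyloxy)-3-methoxyphenyl]propanoyl}oxazolidin-2-one; 45 tert-butyl bromoacetate
Product: 47 tert-butyl (3S)-4-[(4R)-4-benzyl-2-oxooxazolidin-3-yl]-3-[4-(tert-butyldimethylsilyloxy)-3-methoxybenzyl]-4-oxobutanoate, via sodium enolate 46 (not isolated)
Conditions: NaN(SiMe3)2 (1.1 equiv), THF, −78 °C; then 45, −78 to −40 °C
Reagents that add atoms: none
Why: Evans asymmetric alkylation: the chelated Z-enolate is alkylated on the face away from the auxiliary benzyl group, which with the (R)-auxiliary gives the (S) centre that becomes C8'.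

Step 26
Reactants: 47 tert-butyl (3S)-4-[(4R)-4-benzyl-2-oxooxazolidin-3-yl]-3-[4-(tert-butyldimethylsilyloxy)-3-methoxybenzyl]-4-oxobutanoate
Product: 49 (S)-4-[4-(tert-butyldimethylsilyloxy)-3-methoxybenzyl]dihydrofuran-2(3H)-one, via hydroxy ester 48 (not isolated)
Conditions: LiBH4, THF–MeOH (1 equiv), 0 °C; then TsOH·H2O (cat.), CH2Cl2, rt
Reagents that add atoms: none
Why: Reductive removal of the auxiliary from the imide carbonyl (the tert-butyl ester is not reduced), then acid-catalysed lactonisation with loss of tert-butanol; the stereocentre is not involved.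

Step 27
Reactants: 49 (S)-4-[4-(tert-butyldimethylsilyloxy)-3-methoxybenzyl]dihydrofuran-2(3H)-one; 38 B–C–D tris(tert-butyldimethylsilyloxymethyl) ring B carbaldehyde bearing ring E as 4-(tert-butyldimethylsilyloxy)-3-methoxyphenyl
Product: 51 (3R,4S)-3-[ArX(hydroxy)methyl]-4-[4-(tert-butyldimethylsilyloxy)-3-methoxybenzyl]dihydrofuran-2(3H)-one (trans lactone as C7 carbinol epimers), via lithium enolate 50 (not isolated)
Conditions: 49 (1.5 equiv), LiN(SiMe3)2 (1.6 equiv), THF, −78 °C; then 38; AcOH, −78 °C
Reagents that add atoms: none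
Why: Aldol addition of a lactone lithium enolate to an aryl aldehyde; the aldehyde approaches anti to the β-benzyl group, which sets C8 trans to C8'. The carbinol centre need not be controlled.

Step 28
Reactants: 51 (3R,4S)-3-[ArX(hydroxy)methyl]-4-[4-(tert-butyldimethylsilyloxy)-3-methoxybenzyl]dihydrofuran-2(3H)-one
Product: 52 (2S,3S)-2-[ArX(hydroxy)methyl]-3-[4-(tert-butyldimethylsilyloxy)-3-methoxybenzyl]butane-1,4-diol (C7 carbinol epimers)
Conditions: LiBH4, THF, 0 °C to rt
Reagents that add atoms: none
Why: Hydride reduction of the lactone to the 1,4-diol; LiBH4 is mild enough to spare the aryl silyl ethers and to limit retro-aldol cleavage.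

Step 29
Reactants: 52 (2S,3S)-2-[ArX(hydroxy)methyl]-3-[4-(tert-butyldimethylsilyloxy)-3-methoxybenzyl]butane-1,4-diol
Product: 53 pentakis(tert-butyldimethylsilyl) ether of the target leaving the C9 hydroxyl free (7R,8S,8'S tetrahydrofuran)
Conditions: camphor-10-sulfonic acid (10 mol %), CH2Cl2, 0 °C
Reagents that add atoms: none
Why: Acid-promoted SN1 etherification of the kind used for lariciresinol-type closures: the C7 hydroxyl ionises to a cation stabilised by the para oxygen of ring B and the C9' hydroxyl closes the five-membered ring, so both carbinol epimers converge and the aryl group ends trans to the C8 substituent. Low acid loading and temperature are meant to stop the reaction before ring A attacks C7 or a C2–O bond ionises.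

Step 30
Reactants: 53 pentakis(tert-butyldimethylsilyl) ether of the target leaving the C9 hydroxyl free
Product: 54 target CNP0267891.2
Conditions: Bu4NF, AcOH (1:1), THF, 0 °C to rt
Reagents that add atoms: none
Why: Fluoride cleavage of the three alkyl and two aryl silyl ethers; the acetic acid buffer keeps the freed phenols protonated, and no stereocentre is touched.

## Compound list

1 | methyl vanillate | COC(=O)c1ccc(O)c(OC)c1 | starting material
2 | methyl 3-bromo-4-hydroxy-5-methoxybenzoate | COC(=O)c1cc(Br)c(O)c(OC)c1 | intermediate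
3 | tributyl(1-ethoxyvinyl)stannane | CCCC[Sn](CCCC)(CCCC)C(=C)OCC | starting material
4 | methyl 3-(1-ethoxyvinyl)-4-hydroxy-5-methoxybenzoate (not isolated) | COC(=O)c1cc(C(=C)OCC)c(O)c(OC)c1 | intermediate
5 | methyl 3-acetyl-4-hydroxy-5-methoxybenzoate | COC(=O)c1cc(C(C)=O)c(O)c(OC)c1 | intermediate
6 | N,N-dimethylformamide dimethyl acetal | COC(OC)N(C)C | starting material
7 | methyl 3-[(E)-3-(dimethylamino)acryloyl]-4-hydroxy-5-methoxybenzoate (not isolated) | COC(=O)c1cc(C(=O)/C=C/N(C)C)c(O)c(OC)c1 | intermediate
8 | methyl 8-methoxy-4-oxo-4H-chromene-6-carboxylate | COC(=O)c1cc(OC)c2occc(=O)c2c1 | intermediate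
9 | 2-bromo-6-methoxyphenol | COc1cccc(Br)c1O | starting material
10 | 2-bromo-6-methoxyphenyl pivalate | COc1cccc(Br)c1OC(=O)C(C)(C)C | intermediate
11 | bis(pinacolato)diboron | CC1(C)OB(OC1(C)C)B1OC(C)(C)C(C)(C)O1 | starting material
12 | 2-bromo-6-methoxy-4-(4,4,5,5-tetramethyl-1,3,2-dioxaborolan-2-yl)phenyl pivalate (not isolated) | COc1cc(B2OC(C)(C)C(C)(C)O2)cc(Br)c1OC(=O)C(C)(C)C | intermediate
13 | [3-bromo-5-methoxy-4-(pivaloyloxy)phenyl]boronic acid | COc1cc(B(O)O)cc(Br)c1OC(=O)C(C)(C)C | intermediate
14 | methyl (2S)-2-[3-bromo-5-methoxy-4-(pivaloyloxy)phenyl]-8-methoxy-4-oxochroman-6-carboxylate | COC(=O)c1cc(OC)c2c(c1)C(=O)C[C@@H](c1cc(OC)c(OC(=O)C(C)(C)C)c(Br)c1)O2 | intermediate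
15 | methyl (2S)-2-[3-bromo-5-methoxy-4-(pivaloyloxy)phenyl]-4,8-dimethoxy-2H-chromene-6-carboxylate (not isolated) | COC(=O)c1cc(OC)c2c(c1)C(OC)=C[C@@H](c1cc(OC)c(OC(=O)C(C)(C)C)c(Br)c1)O2 | intermediate
16 | dimethyl (2S,3S)-2-[3-bromo-5-methoxy-4-(pivaloyloxy)phenyl]-7-methoxy-2,3-dihydrobenzofuran-3,5-dicarboxylate | COC(=O)c1cc(OC)c2c(c1)[C@H](C(=O)OC)[C@@H](c1cc(OC)c(OC(=O)C(C)(C)C)c(Br)c1)O2 | intermediate
17 | dimethyl (2S,3S)-2-[3-(1-ethoxyvinyl)-5-methoxy-4-(pivaloyloxy)phenyl]-7-methoxy-2,3-dihydrobenzofuran-3,5-dicarboxylate (not isolated) | COC(=O)c1cc(OC)c2c(c1)[C@H](C(=O)OC)[C@@H](c1cc(OC)c(OC(=O)C(C)(C)C)c(C(=C)OCC)c1)O2 | intermediate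
18 | dimethyl (2S,3S)-2-[3-acetyl-5-methoxy-4-(pivaloyloxy)phenyl]-7-methoxy-2,3-dihydrobenzofuran-3,5-dicarboxylate | COC(=O)c1cc(OC)c2c(c1)[C@H](C(=O)OC)[C@@H](c1cc(OC)c(OC(=O)C(C)(C)C)c(C(C)=O)c1)O2 | intermediate
19 | dimethyl (2S,3S)-2-(3-acetyl-4-hydroxy-5-methoxyphenyl)-7-methoxy-2,3-dihydrobenzofuran-3,5-dicarboxylate | COC(=O)c1cc(OC)c2c(c1)[C@H](C(=O)OC)[C@@H](c1cc(OC)c(O)c(C(C)=O)c1)O2 | intermediate
20 | dimethyl (2S,3S)-2-{3-[(E)-3-(dimethylamino)acryloyl]-4-hydroxy-5-methoxyphenyl}-7-methoxy-2,3-dihydrobenzofuran-3,5-dicarboxylate (not isolated) | COC(=O)c1cc(OC)c2c(c1)[C@H](C(=O)OC)[C@@H](c1cc(OC)c(O)c(C(=O)/C=C/N(C)C)c1)O2 | intermediate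
21 | dimethyl (2S,3S)-7-methoxy-2-(8-methoxy-4-oxo-4H-chromen-6-yl)-2,3-dihydrobenzofuran-3,5-dicarboxylate | COC(=O)c1cc(OC)c2c(c1)[C@H](C(=O)OC)[C@@H](c1cc(OC)c3occc(=O)c3c1)O2 | intermediate
22 | dimethyl (2S,3S)-2-{(2S)-2-[3-bromo-5-methoxy-4-(pivaloyloxy)phenyl]-8-methoxy-4-oxochroman-6-yl}-7-methoxy-2,3-dihydrobenzofuran-3,5-dicarboxylate | COC(=O)c1cc(OC)c2c(c1)[C@H](C(=O)OC)[C@@H](c1cc(OC)c3c(c1)C(=O)C[C@@H](c1cc(OC)c(OC(=O)C(C)(C)C)c(Br)c1)O3)O2 | intermediate
23 | dimethyl (2S,3S)-2-{(2S)-2-[3-bromo-5-methoxy-4-(pivaloyloxy)phenyl]-4,8-dimethoxy-2H-chromen-6-yl}-7-methoxy-2,3-dihydrobenzofuran-3,5-dicarboxylate (not isolated) | COC(=O)c1cc(OC)c2c(c1)[C@H](C(=O)OC)[C@@H](c1cc(OC)c3c(c1)C(OC)=C[C@@H](c1cc(OC)c(OC(=O)C(C)(C)C)c(Br)c1)O3)O2 | intermediate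
24 | B–C triester bearing ring D as bromo pivalate: dimethyl (2S,3S)-2-{(2S,3S)-2-[3-bromo-5-methoxy-4-(pivaloyloxy)phenyl]-7-methoxy-3-(methoxycarbonyl)-2,3-dihydrobenzofuran-5-yl}-7-methoxy-2,3-dihydrobenzofuran-3,5-dicarboxylate | COC(=O)c1cc(OC)c2c(c1)[C@H](C(=O)OC)[C@@H](c1cc(OC)c3c(c1)[C@H](C(=O)OC)[C@@H](c1cc(OC)c(OC(=O)C(C)(C)C)c(Br)c1)O3)O2 | intermediate
25 | dimethyl (2S,3S)-2-{(2S,3S)-2-[3-(1-ethoxyvinyl)-5-methoxy-4-(pivaloyloxy)phenyl]-7-methoxy-3-(methoxycarbonyl)-2,3-dihydrobenzofuran-5-yl}-7-methoxy-2,3-dihydrobenzofuran-3,5-dicarboxylate (not isolated) | COC(=O)c1cc(OC)c2c(c1)[C@H](C(=O)OC)[C@@H](c1cc(OC)c3c(c1)[C@H](C(=O)OC)[C@@H](c1cc(OC)c(OC(=O)C(C)(C)C)c(C(=C)OCC)c1)O3)O2 | intermediate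
26 | B–C triester bearing ring D as acetyl pivalate: dimethyl (2S,3S)-2-{(2S,3S)-2-[3-acetyl-5-methoxy-4-(pivaloyloxy)phenyl]-7-methoxy-3-(methoxycarbonyl)-2,3-dihydrobenzofuran-5-yl}-7-methoxy-2,3-dihydrobenzofuran-3,5-dicarboxylate | COC(=O)c1cc(OC)c2c(c1)[C@H](C(=O)OC)[C@@H](c1cc(OC)c3c(c1)[C@H](C(=O)OC)[C@@H](c1cc(OC)c(OC(=O)C(C)(C)C)c(C(C)=O)c1)O3)O2 | intermediate
27 | B–C triester bearing ring D as acetyl phenol: dimethyl (2S,3S)-2-[(2S,3S)-2-(3-acetyl-4-hydroxy-5-methoxyphenyl)-7-methoxy-3-(methoxycarbonyl)-2,3-dihydrobenzofuran-5-yl]-7-methoxy-2,3-dihydrobenzofuran-3,5-dicarboxylate | COC(=O)c1cc(OC)c2c(c1)[C@H](C(=O)OC)[C@@H](c1cc(OC)c3c(c1)[C@H](C(=O)OC)[C@@H](c1cc(OC)c(O)c(C(C)=O)c1)O3)O2 | intermediate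
28 | dimethyl (2S,3S)-2-[(2S,3S)-2-{3-[(E)-3-(dimethylamino)acryloyl]-4-hydroxy-5-methoxyphenyl}-7-methoxy-3-(methoxycarbonyl)-2,3-dihydrobenzofuran-5-yl]-7-methoxy-2,3-dihydrobenzofuran-3,5-dicarboxylate (not isolated) | COC(=O)c1cc(OC)c2c(c1)[C@H](C(=O)OC)[C@@H](c1cc(OC)c3c(c1)[C@H](C(=O)OC)[C@@H](c1cc(OC)c(O)c(C(=O)/C=C/N(C)C)c1)O3)O2 | intermediate
29 | ring D chromone of the B–C triester: dimethyl (2S,3S)-7-methoxy-2-[(2S,3S)-7-methoxy-3-(methoxycarbonyl)-2-(8-methoxy-4-oxo-4H-chromen-6-yl)-2,3-dihydrobenzofuran-5-yl]-2,3-dihydrobenzofuran-3,5-dicarboxylate | COC(=O)c1cc(OC)c2c(c1)[C@H](C(=O)OC)[C@@H](c1cc(OC)c3c(c1)[C@H](C(=O)OC)[C@@H](c1cc(OC)c4occc(=O)c4c1)O3)O2 | intermediate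
30 | 2-methoxy-4-(4,4,5,5-tetramethyl-1,3,2-dioxaborolan-2-yl)phenol | COc1cc(B2OC(C)(C)C(C)(C)O2)ccc1O | starting material
31 | 2-methoxy-4-(4,4,5,5-tetramethyl-1,3,2-dioxaborolan-2-yl)phenyl pivalate | COc1cc(B2OC(C)(C)C(C)(C)O2)ccc1OC(=O)C(C)(C)C | intermediate
32 | [3-methoxy-4-(pivaloyloxy)phenyl]boronic acid | COc1cc(B(O)O)ccc1OC(=O)C(C)(C)C | intermediate
33 | ring D flavanone of the B–C triester: dimethyl (2S,3S)-7-methoxy-2-[(2S,3S)-7-methoxy-3-(methoxycarbonyl)-2-{(2R)-8-methoxy-2-[3-methoxy-4-(pivaloyloxy)phenyl]-4-oxochroman-6-yl}-2,3-dihydrobenzofuran-5-yl]-2,3-dihydrobenzofuran-3,5-dicarboxylate | COC(=O)c1cc(OC)c2c(c1)[C@H](C(=O)OC)[C@@H](c1cc(OC)c3c(c1)[C@H](C(=O)OC)[C@@H](c1cc(OC)c4c(c1)C(=O)C[C@H](c1ccc(OC(=O)C(C)(C)C)c(OC)c1)O4)O3)O2 | intermediate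
34 | dimethyl (2S,3S)-2-[(2S,3S)-2-{(2R)-4,8-dimethoxy-2-[3-methoxy-4-(pivaloyloxy)phenyl]-2H-chromen-6-yl}-7-methoxy-3-(methoxycarbonyl)-2,3-dihydrobenzofuran-5-yl]-7-methoxy-2,3-dihydrobenzofuran-3,5-dicarboxylate (not isolated) | COC(=O)c1cc(OC)c2c(c1)[C@H](C(=O)OC)[C@@H](c1cc(OC)c3c(c1)[C@H](C(=O)OC)[C@@H](c1cc(OC)c4c(c1)C(OC)=C[C@H](c1ccc(OC(=O)C(C)(C)C)c(OC)c1)O4)O3)O2 | intermediate
35 | B–C–D tetraester with ring E pivalate: dimethyl (2S,3S)-7-methoxy-2-[(2S,3S)-7-methoxy-3-(methoxycarbonyl)-2-{(2R,3R)-7-methoxy-3-(methoxycarbonyl)-2-[3-methoxy-4-(pivaloyloxy)phenyl]-2,3-dihydrobenzofuran-5-yl}-2,3-dihydrobenzofuran-5-yl]-2,3-dihydrobenzofuran-3,5-dicarboxylate | COC(=O)c1cc(OC)c2c(c1)[C@H](C(=O)OC)[C@@H](c1cc(OC)c3c(c1)[C@H](C(=O)OC)[C@@H](c1cc(OC)c4c(c1)[C@@H](C(=O)OC)[C@H](c1ccc(OC(=O)C(C)(C)C)c(OC)c1)O4)O3)O2 | intermediate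
36 | B–C–D tetrakis(hydroxymethyl) phenol: {(2S,3R)-2-[(2S,3R)-3-(hydroxymethyl)-2-{(2R,3S)-3-(hydroxymethyl)-2-(4-hydroxy-3-methoxyphenyl)-7-methoxy-2,3-dihydrobenzofuran-5-yl}-7-methoxy-2,3-dihydrobenzofuran-5-yl]-7-methoxy-2,3-dihydrobenzofuran-3,5-diyl}dimethanol | OCc1cc(OC)c2c(c1)[C@H](CO)[C@@H](c1cc(OC)c3c(c1)[C@H](CO)[C@@H](c1cc(OC)c4c(c1)[C@@H](CO)[C@H](c1ccc(O)c(OC)c1)O4)O3)O2 | intermediate
37 | ring B aldehyde triol phenol: (2S,3R)-3-(hydroxymethyl)-2-[(2S,3R)-3-(hydroxymethyl)-2-{(2R,3S)-3-(hydroxymethyl)-2-(4-hydroxy-3-methoxyphenyl)-7-methoxy-2,3-dihydrobenzofuran-5-yl}-7-methoxy-2,3-dihydrobenzofuran-5-yl]-7-methoxy-2,3-dihydrobenzofuran-5-carbaldehyde | O=Cc1cc(OC)c2c(c1)[C@H](CO)[C@@H](c1cc(OC)c3c(c1)[C@H](CO)[C@@H](c1cc(OC)c4c(c1)[C@@H](CO)[C@H](c1ccc(O)c(OC)c1)O4)O3)O2 | intermediate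
38 | tetrakis(tert-butyldimethylsilyl) ring B aldehyde: (2S,3R)-3-(tert-butyldimethylsilyloxymethyl)-2-[(2S,3R)-3-(tert-butyldimethylsilyloxymethyl)-2-{(2R,3S)-3-(tert-butyldimethylsilyloxymethyl)-2-[4-(tert-butyldimethylsilyloxy)-3-methoxyphenyl]-7-methoxy-2,3-dihydrobenzofuran-5-yl}-7-methoxy-2,3-dihydrobenzofuran-5-yl]-7-methoxy-2,3-dihydrobenzofuran-5-carbaldehyde | O=Cc1cc(OC)c2c(c1)[C@H](CO[Si](C)(C)C(C)(C)C)[C@@H](c1cc(OC)c3c(c1)[C@H](CO[Si](C)(C)C(C)(C)C)[C@@H](c1cc(OC)c4c(c1)[C@@H](CO[Si](C)(C)C(C)(C)C)[C@H](c1ccc(O[Si](C)(C)C(C)(C)C)c(OC)c1)O4)O3)O2 | intermediate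
39 | 3-(4-hydroxy-3-methoxyphenyl)propanoic acid | COc1cc(CCC(=O)O)ccc1O | starting material
40 | tert-butyldimethylsilyl 3-[4-(tert-butyldimethylsilyloxy)-3-methoxyphenyl]propanoate (not isolated) | COc1cc(CCC(=O)O[Si](C)(C)C(C)(C)C)ccc1O[Si](C)(C)C(C)(C)C | intermediate
41 | 3-[4-(tert-butyldimethylsilyloxy)-3-methoxyphenyl]propanoic acid | COc1cc(CCC(=O)O)ccc1O[Si](C)(C)C(C)(C)C | intermediate
42 | (R)-4-benzyloxazolidin-2-one | O=C1N[C@H](Cc2ccccc2)CO1 | starting material
43 | mixed pivalic anhydride of 41 (not isolated) | COc1cc(CCC(=O)OC(=O)C(C)(C)C)ccc1O[Si](C)(C)C(C)(C)C | intermediate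
44 | (R)-4-benzyl-3-{3-[4-(tert-butyldimethylsilyloxy)-3-methoxyphenyl]propanoyl}oxazolidin-2-one | COc1cc(CCC(=O)N2[C@H](Cc3ccccc3)COC2=O)ccc1O[Si](C)(C)C(C)(C)C | intermediate
45 | tert-butyl bromoacetate | CC(C)(C)OC(=O)CBr | starting material
46 | sodium (Z)-enolate of 44 (not isolated) | [Na+].COc1cc(C/C=C(\[O-])N2[C@H](Cc3ccccc3)COC2=O)ccc1O[Si](C)(C)C(C)(C)C | intermediate
47 | tert-butyl (3S)-4-[(4R)-4-benzyl-2-oxooxazolidin-3-yl]-3-[4-(tert-butyldimethylsilyloxy)-3-methoxybenzyl]-4-oxobutanoate | COc1cc(C[C@@H](CC(=O)OC(C)(C)C)C(=O)N2[C@H](Cc3ccccc3)COC2=O)ccc1O[Si](C)(C)C(C)(C)C | intermediate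
48 | tert-butyl (3S)-3-[4-(tert-butyldimethylsilyloxy)-3-methoxybenzyl]-4-hydroxybutanoate (not isolated) | COc1cc(C[C@@H](CC(=O)OC(C)(C)C)CO)ccc1O[Si](C)(C)C(C)(C)C | intermediate
49 | (S)-4-[4-(tert-butyldimethylsilyloxy)-3-methoxybenzyl]dihydrofuran-2(3H)-one | COc1cc(C[C@@H]2COC(=O)C2)ccc1O[Si](C)(C)C(C)(C)C | intermediate
50 | lithium enolate of 49 (not isolated) | [Li+].COc1cc(C[C@@H]2COC([O-])=C2)ccc1O[Si](C)(C)C(C)(C)C | intermediate
51 | (3R,4S)-3-[ArX(hydroxy)methyl]-4-[4-(tert-butyldimethylsilyloxy)-3-methoxybenzyl]dihydrofuran-2(3H)-one, trans lactone, C7 carbinol epimers | COc1cc(C[C@@H]2COC(=O)[C@H]2C(O)c2cc(OC)c3c(c2)[C@H](CO[Si](C)(C)C(C)(C)C)[C@@H](c2cc(OC)c4c(c2)[C@H](CO[Si](C)(C)C(C)(C)C)[C@@H](c2cc(OC)c5c(c2)[C@@H](CO[Si](C)(C)C(C)(C)C)[C@H](c2ccc(O[Si](C)(C)C(C)(C)C)c(OC)c2)O5)O4)O3)ccc1O[Si](C)(C)C(C)(C)C | intermediate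
52 | (2S,3S)-2-[ArX(hydroxy)methyl]-3-[4-(tert-butyldimethylsilyloxy)-3-methoxybenzyl]butane-1,4-diol, C7 carbinol epimers | COc1cc(C[C@H](CO)[C@@H](CO)C(O)c2cc(OC)c3c(c2)[C@H](CO[Si](C)(C)C(C)(C)C)[C@@H](c2cc(OC)c4c(c2)[C@H](CO[Si](C)(C)C(C)(C)C)[C@@H](c2cc(OC)c5c(c2)[C@@H](CO[Si](C)(C)C(C)(C)C)[C@H](c2ccc(O[Si](C)(C)C(C)(C)C)c(OC)c2)O5)O4)O3)ccc1O[Si](C)(C)C(C)(C)C | intermediate
53 | pentakis(tert-butyldimethylsilyl) ether of the target with free C9 hydroxyl (7R,8S,8'S) | COc1cc(C[C@@H]2CO[C@@H](c3cc(OC)c4c(c3)[C@H](CO[Si](C)(C)C(C)(C)C)[C@@H](c3cc(OC)c5c(c3)[C@H](CO[Si](C)(C)C(C)(C)C)[C@@H](c3cc(OC)c6c(c3)[C@@H](CO[Si](C)(C)C(C)(C)C)[C@H](c3ccc(O[Si](C)(C)C(C)(C)C)c(OC)c3)O6)O5)O4)[C@@H]2CO)ccc1O[Si](C)(C)C(C)(C)C | intermediate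
54 | CNP0267891.2 | COc1cc(C[C@@H]2CO[C@@H](c3cc(OC)c4c(c3)[C@H](CO)[C@@H](c3cc(OC)c5c(c3)[C@H](CO)[C@@H](c3cc(OC)c6c(c3)[C@@H](CO)[C@H](c3ccc(O)c(OC)c3)O6)O5)O4)[C@@H]2CO)ccc1O | target

## Step count and least certain steps

Total: 30 steps. Longest linear sequence: 22 steps from 1 (steps 1–3, 6–15, 18–22, 27–30). The side branches are steps 4–5 (to 13), 16–17 (to 32) and 23–26 (to 49).

**Key step (step 7).**
- What may go wrong: the C2 aryl group may migrate in place of the fused ring; the C3 iodane may eliminate to the flavone; C3 may simply be methoxylated; and optical purity at C2 may erode through acid-promoted opening of the pyranone to the chalcone and reclosure, which the ring B ester makes easier by improving the phenol as a leaving group.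
- Fallback (acid-free Wolff ring contraction, forming the same C3–C3a bond by a ketene path): from 14, trifluoroacetylation (LiN(SiMe3)2, CF3CO2CH2CF3, THF, −78 °C) gives the 3-trifluoroacetyl ketone F1, which is not isolated and is treated with MsN3, Et3N and H2O in MeCN to give the 3-diazo ketone F2. Irradiation of F2 in MeOH moves C4a to C3 with loss of nitrogen, and methanol adds to the ketene to give the ester as a C3 mixture that contains the cis diester F3. DBU equilibration converts F3 to the trans isomer, and the route is rejoined at 16.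

**Risk at the second contraction (step 12; likewise step 19).**
- What may go wrong: in the sulfuric acid medium the C2–O bond of the unit already built may ionise, since its aryl group carries a para ether oxygen once the ketone is ketalised. Methanol capture or oxidation of the phenol so freed would follow. The C3 ester slows this but may not stop it.
- Fallback: from 22, the same acid-free sequence. LiN(SiMe3)2 and CF3CO2CH2CF3 at −78 °C give the trifluoroacetyl ketone F4 (not isolated), MsN3 and Et3N give the diazo ketone F5, and irradiation in MeOH gives the ring-contracted ester as a mixture that contains the C unit cis epimer F6. DBU equilibration returns to the route at 24. The ketone stays in place until nitrogen is lost, so the para oxygen remains a poor donor throughout.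

**Risk at the pivalate removal (step 9; likewise step 14).**
- What may go wrong: the phenoxide formed is para to C2 of the finished unit and may expel the ring B phenoxide to give a quinone methide, which could tautomerise irreversibly through the acidic C3–H to a ring-opened stilbene ester. Slow methanolysis of the hindered pivalate would lengthen the exposure.
- Fallback (change of order, so that no free phenoxide is formed): from 18, condensation with 6 is run first and gives the O-pivaloyl enaminone F7. HCl in MeOH at 50 °C then cleaves the pivalate by acid methanolysis, and the phenol closes at once onto the protonated enaminone. The route is rejoined at 21, and 19 and 20 are bypassed.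

**Risk at the conjugate additions (step 18; likewise steps 6 and 11).**
- What may go wrong: facial selectivity may be poor or of the wrong sense. In step 18 the chromone is already chiral and the addition must run opposite to the first two, so catalyst and substrate control may not agree. Transmetalation of the electron-poor boronic acid may also be slow.
- Fallback (different metal, ligand class and enantio-determining step): from 29 and 32, catalysis by monovalent rhodium ([RhCl(C2H4)2]2, chiral diene ligand, aq. K3PO4, dioxane, rt), in which an aryl–rhodium species inserts the chromone double bond. It rejoins the route at 33 and makes no new compound (F0). Because 33 and its C2 epimer are diastereomers, a minor epimer could also be removed by chromatography.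

**Risk at the acetyl installation (step 2).**
- What may go wrong: oxidative addition to the electron-rich ortho-bromophenol may be slow, and the acidic phenol may protodestannylate 3.
- Fallback (C–C bond by acyl migration in place of cross-coupling): from 1, acetylation (Ac2O, pyridine) gives methyl 4-acetoxy-3-methoxybenzoate F8, and Fries rearrangement in neat CF3SO3H at 60 °C (chosen over AlCl3 to spare the methyl ether) moves the acetyl group to the position ortho to oxygen. The route is rejoined at 5, and 2 and 4 are bypassed.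

## Further compounds

F1 | step 7 | methyl (2S)-2-[3-bromo-5-methoxy-4-(pivaloyloxy)phenyl]-8-methoxy-4-oxo-3-(trifluoroacetyl)chroman-6-carboxylate (not isolated) | COC(=O)c1cc(OC)c2c(c1)C(=O)C(C(=O)C(F)(F)F)[C@@H](c1cc(OC)c(OC(=O)C(C)(C)C)c(Br)c1)O2
F2 | step 7 | methyl 2-[3-bromo-5-methoxy-4-(pivaloyloxy)phenyl]-3-diazo-8-methoxy-4-oxochroman-6-carboxylate (same spatial arrangement at C2 as 14; 2R by the sequence rule) | COC(=O)c1cc(OC)c2c(c1)C(=O)C(=[N+]=[N-])[C@@H](c1cc(OC)c(OC(=O)C(C)(C)C)c(Br)c1)O2
F3 | step 7 | dimethyl (2S,3R)-2-[3-bromo-5-methoxy-4-(pivaloyloxy)phenyl]-7-methoxy-2,3-dihydrobenzofuran-3,5-dicarboxylate (cis epimer of 16) | COC(=O)c1cc(OC)c2c(c1)[C@@H](C(=O)OC)[C@@H](c1cc(OC)c(OC(=O)C(C)(C)C)c(Br)c1)O2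
F4 | step 12 | 3-trifluoroacetyl derivative of 22 at the chromanone (not isolated) | COC(=O)c1cc(OC)c2c(c1)[C@H](C(=O)OC)[C@@H](c1cc(OC)c3c(c1)C(=O)C(C(=O)C(F)(F)F)[C@@H](c1cc(OC)c(OC(=O)C(C)(C)C)c(Br)c1)O3)O2
F5 | step 12 | 3-diazo derivative of 22 at the chromanone | COC(=O)c1cc(OC)c2c(c1)[C@H](C(=O)OC)[C@@H](c1cc(OC)c3c(c1)C(=O)C(=[N+]=[N-])[C@@H](c1cc(OC)c(OC(=O)C(C)(C)C)c(Br)c1)O3)O2
F6 | step 12 | epimer of 24 with the C unit cis (B unit 2S,3S; C unit 2S,3R) | COC(=O)c1cc(OC)c2c(c1)[C@H](C(=O)OC)[C@@H](c1cc(OC)c3c(c1)[C@@H](C(=O)OC)[C@@H](c1cc(OC)c(OC(=O)C(C)(C)C)c(Br)c1)O3)O2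
F7 | step 9 | dimethyl (2S,3S)-2-{3-[(E)-3-(dimethylamino)acryloyl]-5-methoxy-4-(pivaloyloxy)phenyl}-7-methoxy-2,3-dihydrobenzofuran-3,5-dicarboxylate | COC(=O)c1cc(OC)c2c(c1)[C@H](C(=O)OC)[C@@H](c1cc(OC)c(OC(=O)C(C)(C)C)c(C(=O)/C=C/N(C)C)c1)O2
F0 | step 18 | none | none
F8 | step 2 | methyl 4-acetoxy-3-methoxybenzoate | COC(=O)c1ccc(OC(C)=O)c(OC)c1
A1 | alternative 1 | trans-disubstituted menthyloxy butyrolactone from the three-component union (C7 carbinol mixture) | COc5cc(C6(SCCCS6)[C@@H]7[C@@H](O[C@H]8C[C@@H](C)CC[C@@H]8C(C)C)OC(=O)[C@H]7C(O)c1cc(OC)c2c(c1)[C@H](CO[Si](C)(C)C(C)(C)C)[C@@H](c1cc(OC)c3c(c1)[C@H](CO[Si](C)(C)C(C)(C)C)[C@@H](c1cc(OC)c4c(c1)[C@@H](CO[Si](C)(C)C(C)(C)C)[C@H](c1ccc(O[Si](C)(C)C(C)(C)C)c(OC)c1)O4)O3)O2)ccc5O[Si](C)(C)C(C)(C)C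
A2 | alternative 1 | 2-[4-(tert-butyldimethylsilyloxy)-3-methoxyphenyl]-1,3-dithiane | COc1cc(C2SCCCS2)ccc1O[Si](C)(C)C(C)(C)C
A3 | alternative 1 | (5S)-5-[(1S,2R,5S)-menthyloxy]furan-2(5H)-one | O=C1C=C[C@@H](O[C@H]2C[C@@H](C)CC[C@@H]2C(C)C)O1
A4 | alternative 2 | trans,trans bis(dihydrobenzofuran) triester joined to the silylated D unit | COC(=O)c1cc(OC)c2c(c1)[C@H](C(=O)OC)[C@@H](c1cc(OC)c3c(c1)[C@H](C(=O)OC)[C@@H](c1cc(OC)c4c(c1)[C@@H](CO[Si](C)(C)C(C)(C)C)[C@H](c1ccc(O[Si](C)(C)C(C)(C)C)c(OC)c1)O4)O3)O2
A5 | alternative 2 | open bis(aryl diazoacetate) with two benzyl aryl ether links | COC(=O)c1cc(OC)c(OCc2cc(OC)c(OCc3cc(OC)c4c(c3)[C@@H](CO[Si](C)(C)C(C)(C)C)[C@H](c3ccc(O[Si](C)(C)C(C)(C)C)c(OC)c3)O4)c(C(=[N+]=[N-])C(=O)OC)c2)c(C(=[N+]=[N-])C(=O)OC)c1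
A6 | alternative 3 | methyl (2R,3S)-trans-2-[4-(tert-butyldimethylsilyloxy)-3-methoxyphenyl]-3-(tert-butyldimethylsilyloxymethyl)-7-methoxy-2,3-dihydrobenzofuran-5-carboxylate | COC(=O)c1cc(OC)c2c(c1)[C@@H](CO[Si](C)(C)C(C)(C)C)[C@H](c1ccc(O[Si](C)(C)C(C)(C)C)c(OC)c1)O2
A7 | alternative 3 | methyl 3-[2-(tert-butyldimethylsilyloxy)-1-(p-tolylsulfonyl)ethyl]-4-hydroxy-5-methoxybenzoate | COC(=O)c1cc(OC)c(O)c(C(CO[Si](C)(C)C(C)(C)C)S(=O)(=O)c2ccc(C)cc2)c1
A8 | alternative 3 | (2R,5R)-1-[4-(tert-butyldimethylsilyloxy)-3-methoxybenzyl]-2,5-dimethylthiolanium triflate (enantiomer illustrative) | COc1cc(C[S+]2[C@H](C)CC[C@H]2C)ccc1O[Si](C)(C)C(C)(C)C.[O-]S(=O)(=O)C(F)(F)F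
A9 | alternative 3 | ortho-quinone methide from A7 | COC(=O)C1=CC(=CCO[Si](C)(C)C(C)(C)C)C(=O)C(OC)=C1
A10 | alternative 3 | sulfonium ylide from A8 | COc1cc([CH-][S+]2[C@H](C)CC[C@H]2C)ccc1O[Si](C)(C)C(C)(C)C
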